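The quinone ring is read as an oxidised 5-alkylresorcinol: the oxygens on C1 and C5 lie meta across C6–H, and ring carbon C3, C1′, the C2′ carbinol and the undecyl tail are the unbroken carbon chain of (R)-3-hydroxytetradecanoic acid. A single Michael–Claisen annulation of dimethyl malonate onto a methyl enone therefore creates both new ring C–C bonds and the only carbocycle, with no aryl–alkyl coupling and no reaction at C2′. Its precursor is the (E)-δ-silyloxy enone made from the silylated hydroxy aldehyde and an acetonyl ylide. Aromatisation, para-oxidation and Thiele–Winter acetoxylation later add the C4 and C2 oxygens; the last also converts the silyl ether into the acetate.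

Key step: step 5

Remark: the target is taken as the 2-hydroxy-1,4-benzoquinone tautomer drawn, with C2′ of R configuration. Ring numbering: C1 (C=O next to C2), C2 (OH), C3 (side chain), C4 (C=O), C5 (OMe), C6 (H); side chain C1′ (CH2) and C2′ (CHOAc).

Step 1
Reactants: 1 (R)-3-hydroxytetradecanoic acid
Product: 2 methyl (R)-3-hydroxytetradecanoate
Conditions: MeOH, H2SO4 (cat.), reflux
Reagents that add atoms: methanol, CO
Why: Fischer esterification of the acid under acid catalysis, which does not involve the C3 carbinol centre.

Step 2
Reactants: 2 methyl (R)-3-hydroxytetradecanoate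
Product: 3 methyl (R)-3-(tert-butyldimethylsilyloxy)tetradecanoate
Conditions: TBSCl, imidazole, DMF, rt
Reagents that add atoms: tert-butyldimethylsilyl chloride, CC(C)(C)[Si](C)(C)Cl
Why: Imidazole-promoted silylation of a secondary alcohol gives a base-stable ether that is a poor leaving group for the β-elimination that threatens later steps; the stereocentre is not touched.

Step 3
Reactants: 3 methyl (R)-3-(tert-butyldimethylsilyloxy)tetradecanoate
Product: 4 (R)-3-(tert-butyldimethylsilyloxy)tetradecanal
Conditions: i-Bu2AlH, CH2Cl2, −78 °C; MeOH, then aq. potassium sodium tartrate (KNaC4H4O6)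
Reagents that add atoms: none
Why: Half-reduction of a methyl ester with i-Bu2AlH at low temperature should stop at the aluminium hemiacetal, which releases the aldehyde only on work-up; the stereocentre is β to the carbonyl and cannot epimerise.

Step 4
Reactants: 4 (R)-3-(tert-butyldimethylsilyloxy)tetradecanal; 5 1-(triphenylphosphoranylidene)propan-2-one
Product: 6 (R,E)-6-(tert-butyldimethylsilyloxy)heptadec-3-en-2-one
Conditions: CH2Cl2, reflux
Reagents that add atoms: none
Why: Wittig olefination of an aliphatic aldehyde by a ketone-stabilised ylide should give the (E)-enone, and the ylide is too weakly basic to eliminate the β-silyloxy group.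

Step 5
Reactants: 6 (R,E)-6-(tert-butyldimethylsilyloxy)heptadec-3-en-2-one; 7 dimethyl malonate
Product: 9 methyl 2,4-dioxo-6-[(R)-2-(tert-butyldimethylsilyloxy)tridecyl]cyclohexane-1-carboxylate, via Michael adduct 8 (not isolated)
Conditions: 7 (1.3 equiv), NaOMe (1.15 equiv), MeOH, 0 °C; add 6, rt; then reflux; 1 M HCl to pH 4 at 0 °C
Reagents that add atoms: none
Why: The preformed sodium enolate NaCH(CO2Me)2 adds 1,4 to the enone β-carbon C4 to give adduct 8; proton transfer in methanol then gives the methyl ketone enolate at the former C1 methyl, which acylates on one malonate ester and expels methoxide, and the acidic tricarbonyl product leaves the equilibria as its enolate, so a full equivalent of base is consumed. The closest known reaction type is the Michael–Claisen condensation of alk-3-en-2-ones with malonic esters, as in the dimedone synthesis and the classical route to 5-alkylcyclohexane-1,3-diones. The one carbocycle closes in a 6-exo-trig mode, the attacked ester carbonyl lying outside the forming ring, and only the terminal methyl enolate can close because the internal C3 enolate would need a four-membered ring. No lasting stereocentre is set: the two new ring centres form as a mixture and vanish on aromatisation, while the silyloxy carbon is two atoms from the nearest reacting centre and keeps its R configuration. The selectivity needed is conjugate addition ahead of γ-deprotonation at C5 with E1cB loss of the δ-silyloxy group; it should be secured by the soft, weakly basic malonate anion formed before the enone is added cold, by the poor leaving ability of a silyloxide, and by heating only after the enone is consumed.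

Step 6
Reactants: 9 methyl 2,4-dioxo-6-[(R)-2-(tert-butyldimethylsilyloxy)tridecyl]cyclohexane-1-carboxylate
Product: 11 5-[(R)-2-(tert-butyldimethylsilyloxy)tridecyl]cyclohexane-1,3-dione, via keto acid 10 (not isolated)
Conditions: NaOH (2 M aq.), MeOH, 60 °C; then 1 M HCl to pH 3–4, 50 °C
Reagents that add atoms: none
Why: Saponification followed by acidification gives a β-keto acid that should lose CO2 through the usual cyclic transition state on gentle warming, and the pH is kept near 3–4 so that the secondary silyl ether survives.

Step 7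
Reactants: 11 5-[(R)-2-(tert-butyldimethylsilyloxy)tridecyl]cyclohexane-1,3-dione
Product: 12 3-methoxy-5-[(R)-2-(tert-butyldimethylsilyloxy)tridecyl]cyclohex-2-en-1-one
Conditions: TMSCHN2 (2 M in hexanes), MeOH, toluene, 0 °C to rt
Reagents that add atoms: (trimethylsilyl)diazomethane, C[Si](C)(C)C=[N+]=[N-]
Why: O-Methylation of the acidic enol of a cyclic 1,3-dione by a diazoalkane proceeds under neutral conditions that spare the silyl ether; the two enol oxygens are constitutionally equivalent, so the products differ only at ring C5, a centre that the next step erases.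

Step 8
Reactants: 12 3-methoxy-5-[(R)-2-(tert-butyldimethylsilyloxy)tridecyl]cyclohex-2-en-1-one
Product: 15 3-methoxy-5-[(R)-2-(tert-butyldimethylsilyloxy)tridecyl]phenol, via selenide 13 (not isolated), via selenoxide 14 (not isolated)
Conditions: LiN(i-Pr)2, THF, −78 °C; PhSeCl, −78 °C; then H2O2 (30% aq.), pyridine, CH2Cl2, 0 °C to rt
Reagents that add atoms: none
Why: Kinetic α′-deprotonation of the vinylogous ester at C6, selenenylation trans to the C5 substituent and selenoxide syn-elimination across C5–C6 should give a cross-conjugated cyclohexadienone that is the keto tautomer of the phenol and aromatises at once (selenoxide elimination route from cyclohexenones to phenols).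

Step 9
Reactants: 15 3-methoxy-5-[(R)-2-(tert-butyldimethylsilyloxy)tridecyl]phenol
Product: 16 2-methoxy-6-[(R)-2-(tert-butyldimethylsilyloxy)tridecyl]-1,4-benzoquinone
Conditions: (KSO3)2NO (2.5 equiv), aq. KH2PO4, CH2Cl2, methyltrioctylammonium chloride (cat.), rt
Reagents that add atoms: potassium nitrosodisulfonate (KSO3)2NO, [K+].[K+].[O-]S(=O)(=O)N([O])S(=O)(=O)[O-]
Why: Teuber oxidation, in which one nitrosodisulfonate radical removes the phenolic hydrogen and a second delivers oxygen to the free para carbon between the methoxy group and the side chain, should give the para-quinone, and the buffered medium leaves the silyl ether intact.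

Step 10
Reactants: 16 2-methoxy-6-[(R)-2-(tert-butyldimethylsilyloxy)tridecyl]-1,4-benzoquinone
Product: 18 3-[(R)-2-acetoxytridecyl]-5-methoxybenzene-1,2,4-triyl triacetate, via acetoxyalkyl quinone 17 (not isolated)
Conditions: Ac2O, H2SO4 (conc., cat.), 0 °C to rt
Reagents that add atoms: acetic anhydride, CC(=O)OC(C)=O
Why: Thiele–Winter acetoxylation, in which the strongly acidic anhydride first exchanges the silyl ether for acetate by Si–O cleavage (so the C2′–O bond and its configuration are untouched) and acetate then adds 1,4 at the free ring carbon next to the side chain, the other free carbon being the electron-rich β-carbon of the methoxy enol ether, before enolisation and acetylation give the triacetoxyarene.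

Step 11
Reactants: 18 3-[(R)-2-acetoxytridecyl]-5-methoxybenzene-1,2,4-triyl triacetate
Product: 20 (R)-1-(2-hydroxy-5-methoxy-3,6-dioxocyclohexa-1,4-dien-1-yl)tridecan-2-yl acetate, via benzenetriol 19 (not isolated)
Conditions: K2CO3, MeOH (degassed), 0 °C, Ar; then 1 M HCl to pH 6, air, rt
Reagents that add atoms: none
Why: Carbonate-promoted methanolysis should cleave the three aryl acetates, whose leaving groups are phenoxides, well ahead of the unactivated secondary alkyl acetate at 0 °C, and the 1,2,4-benzenetriol released is autoxidised by air to the 2-hydroxy-1,4-benzoquinone once the base is neutralised.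

Compound list
1 | (R)-3-hydroxytetradecanoic acid | CCCCCCCCCCC[C@H](CC(=O)O)O | starting material
2 | methyl (R)-3-hydroxytetradecanoate | CCCCCCCCCCC[C@H](CC(=O)OC)O | intermediate
3 | methyl (R)-3-(tert-butyldimethylsilyloxy)tetradecanoate | CCCCCCCCCCC[C@H](CC(=O)OC)O[Si](C)(C)C(C)(C)C | intermediate
4 | (R)-3-(tert-butyldimethylsilyloxy)tetradecanal | CCCCCCCCCCC[C@H](CC=O)O[Si](C)(C)C(C)(C)C | intermediate
5 | 1-(triphenylphosphoranylidene)propan-2-one | CC(=O)C=P(c1ccccc1)(c1ccccc1)c1ccccc1 | starting material
6 | (R,E)-6-(tert-butyldimethylsilyloxy)heptadec-3-en-2-one | CCCCCCCCCCC[C@H](C/C=C/C(C)=O)O[Si](C)(C)C(C)(C)C | intermediate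
7 | dimethyl malonate | COC(=O)CC(=O)OC | starting material
8 | dimethyl 2-[(6R)-6-(tert-butyldimethylsilyloxy)-2-oxoheptadecan-4-yl]malonate, mixture at C4 | CCCCCCCCCCC[C@H](CC(CC(C)=O)C(C(=O)OC)C(=O)OC)O[Si](C)(C)C(C)(C)C | intermediate (not isolated)
9 | methyl 2,4-dioxo-6-[(R)-2-(tert-butyldimethylsilyloxy)tridecyl]cyclohexane-1-carboxylate, mixture at the two ring centres, largely enolised | CCCCCCCCCCC[C@H](CC1CC(=O)CC(=O)C1C(=O)OC)O[Si](C)(C)C(C)(C)C | intermediate
10 | 2,4-dioxo-6-[(R)-2-(tert-butyldimethylsilyloxy)tridecyl]cyclohexane-1-carboxylic acid | CCCCCCCCCCC[C@H](CC1CC(=O)CC(=O)C1C(=O)O)O[Si](C)(C)C(C)(C)C | intermediate (not isolated)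
11 | 5-[(R)-2-(tert-butyldimethylsilyloxy)tridecyl]cyclohexane-1,3-dione | CCCCCCCCCCC[C@H](CC1CC(=O)CC(=O)C1)O[Si](C)(C)C(C)(C)C | intermediate
12 | 3-methoxy-5-[(R)-2-(tert-butyldimethylsilyloxy)tridecyl]cyclohex-2-en-1-one, both C5 epimers | CCCCCCCCCCC[C@H](CC1CC(=O)C=C(OC)C1)O[Si](C)(C)C(C)(C)C | intermediate
13 | 3-methoxy-6-(phenylselanyl)-5-[(R)-2-(tert-butyldimethylsilyloxy)tridecyl]cyclohex-2-en-1-one | CCCCCCCCCCC[C@H](CC1CC(OC)=CC(=O)C1[Se]c1ccccc1)O[Si](C)(C)C(C)(C)C | intermediate (not isolated)
14 | 3-methoxy-6-(phenylseleninyl)-5-[(R)-2-(tert-butyldimethylsilyloxy)tridecyl]cyclohex-2-en-1-one | CCCCCCCCCCC[C@H](CC1CC(OC)=CC(=O)C1[Se](=O)c1ccccc1)O[Si](C)(C)C(C)(C)C | intermediate (not isolated)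
15 | 3-methoxy-5-[(R)-2-(tert-butyldimethylsilyloxy)tridecyl]phenol | CCCCCCCCCCC[C@H](Cc1cc(O)cc(OC)c1)O[Si](C)(C)C(C)(C)C | intermediate
16 | 2-methoxy-6-[(R)-2-(tert-butyldimethylsilyloxy)tridecyl]-1,4-benzoquinone | CCCCCCCCCCC[C@H](CC1=CC(=O)C=C(OC)C1=O)O[Si](C)(C)C(C)(C)C | intermediate
17 | (R)-1-(5-methoxy-3,6-dioxocyclohexa-1,4-dien-1-yl)tridecan-2-yl acetate | CCCCCCCCCCC[C@H](CC1=CC(=O)C=C(OC)C1=O)OC(C)=O | intermediate (not isolated)
18 | 3-[(R)-2-acetoxytridecyl]-5-methoxybenzene-1,2,4-triyl triacetate | CCCCCCCCCCC[C@H](Cc1c(OC(C)=O)c(OC(C)=O)cc(OC)c1OC(C)=O)OC(C)=O | intermediate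
19 | (R)-1-(2,3,6-trihydroxy-5-methoxyphenyl)tridecan-2-yl acetate | CCCCCCCCCCC[C@H](Cc1c(O)c(O)cc(OC)c1O)OC(C)=O | intermediate (not isolated)
20 | (R)-1-(2-hydroxy-5-methoxy-3,6-dioxocyclohexa-1,4-dien-1-yl)tridecan-2-yl acetate | CCCCCCCCCCC[C@H](CC1=C(O)C(=O)C=C(OC)C1=O)OC(C)=O | target

Total step count: 11. Longest linear sequence: 11 steps, from 1 to 20.

Steps most likely to fail

Step 5. The enone may be deprotonated at its γ-carbon and lose the silyloxy group before malonate adds, or the Claisen closure may stall at the open adduct. The fallback exchanges the roles of the two partners. It sets out from aldehyde 4, which is condensed with methyl (triphenylphosphoranylidene)acetate in toluene at 80 °C to give methyl (R,E)-5-(tert-butyldimethylsilyloxy)hexadec-2-enoate F1, whose γ-hydrogens are much less acidic than those of 6. Methyl acetoacetate and NaOMe in MeOH, first at rt and then at reflux, should add through the acetoacetate carbon to give dimethyl 2-acetyl-3-[(R)-2-(tert-butyldimethylsilyloxy)tridecyl]pentanedioate F2. In F2 the acetyl methyl then acylates on the former enoate ester in a Dieckmann-type closure, and the route is rejoined at dione ester 9.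

Step 8. The selenoxide can eliminate only when selenium lies syn to the single C5 hydrogen, and the electron-rich phenol may be oxidised further by the peroxide and seleninic acid present. The fallback replaces selenium chemistry by a palladium dehydrosilylation. It sets out from enol ether 12, which is deprotonated with LiN(i-Pr)2 and trapped with Me3SiCl in THF at −78 °C to give 1-methoxy-3-(trimethylsilyloxy)-5-[(R)-2-(tert-butyldimethylsilyloxy)tridecyl]cyclohexa-1,3-diene F3. Saegusa–Ito oxidation with Pd(OAc)2 in MeCN at rt should give the same cross-conjugated dienone, which tautomerises, and the route is rejoined at phenol 15 with zerovalent palladium as the spent metal.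

Step 11. The side-chain acetate may be lost together with the aryl acetates, or the hindered aryl acetate between the methoxy group and the side chain may be cleaved too slowly. The fallback gives up kinetic discrimination among four acetates. It sets out from tetraacetate 18, which is fully methanolysed with K2CO3 in MeOH at rt under argon to (R)-3-(2-hydroxytridecyl)-5-methoxybenzene-1,2,4-triol F4. After neutralisation, air should oxidise F4 to 2-hydroxy-3-[(R)-2-hydroxytridecyl]-5-methoxy-1,4-benzoquinone F5. Ac2O and pyridine in CH2Cl2 at 0 °C then give (R)-1-(2-acetoxy-5-methoxy-3,6-dioxocyclohexa-1,4-dien-1-yl)tridecan-2-yl acetate F6. Its quinonyl acetate is a vinylogous anhydride and should be removed alone by aqueous NaHCO3 in THF at 0 °C, and the route is rejoined at target 20.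

Further compounds
F1 | step 5 | methyl (R,E)-5-(tert-butyldimethylsilyloxy)hexadec-2-enoate | CCCCCCCCCCC[C@H](C/C=C/C(=O)OC)O[Si](C)(C)C(C)(C)C
F2 | step 5 | dimethyl 2-acetyl-3-[(R)-2-(tert-butyldimethylsilyloxy)tridecyl]pentanedioate | CCCCCCCCCCC[C@H](CC(CC(=O)OC)C(C(C)=O)C(=O)OC)O[Si](C)(C)C(C)(C)C
F3 | step 8 | 1-methoxy-3-(trimethylsilyloxy)-5-[(R)-2-(tert-butyldimethylsilyloxy)tridecyl]cyclohexa-1,3-diene | CCCCCCCCCCC[C@H](CC1C=C(O[Si](C)(C)C)C=C(OC)C1)O[Si](C)(C)C(C)(C)C
F4 | step 11 | (R)-3-(2-hydroxytridecyl)-5-methoxybenzene-1,2,4-triol | CCCCCCCCCCC[C@H](Cc1c(O)c(O)cc(OC)c1O)O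
F5 | step 11 | 2-hydroxy-3-[(R)-2-hydroxytridecyl]-5-methoxy-1,4-benzoquinone | CCCCCCCCCCC[C@H](CC1=C(O)C(=O)C=C(OC)C1=O)O
F6 | step 11 | (R)-1-(2-acetoxy-5-methoxy-3,6-dioxocyclohexa-1,4-dien-1-yl)tridecan-2-yl acetate | CCCCCCCCCCC[C@H](CC1=C(OC(C)=O)C(=O)C=C(OC)C1=O)OC(C)=O
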